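**Retrosynthetic overview**

1. Target 20 ← O‑methylation of p‑quinol 18 ← methoxide‑mediated excision of a chiral lactate tether from bicyclic dienone lactone 16.
2. 16 ← auxiliary‑directed oxidative dearomatisation of resorcinol‑type phenol 14. The six‑membered carbocycle is aromatic from the start and is dearomatised last; the only ring closed in the route is a temporary 1,4‑dioxan‑2‑one (O on C5 → lactate → O on C4), which is removed again.
3. 14 ← disconnection at the bond between the vinyl CH (C7) and the dimethoxyphenyl ring: one‑flask Zr‑catalysed methylalumination of arylacetylene 9 and Pd coupling with 4‑iodoveratrole. This creates the C8–CH3 bond, the E‑C7=C8 olefin and the vinyl–aryl bond together.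
4. Enabling feature: the O‑bearing quaternary C4 lies para to the C1 carbonyl and ortho to the C5 methoxy carbon, so the cyclohexadienone is an oxidised 4‑substituted resorcinol. Carried as the arene, C4 is an aryl carbon bearing C8≡C7H, which tolerates Me3Al and directs methyl to C8.
5. 9 ← 5‑bromo‑2,4‑dihydroxybenzaldehyde by Suzuki propenylation, regioselective silylation, Mitsunobu etherification with lactamide and Ohira–Bestmann homologation.

Key step: step 5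

Assumption: in step 7 the lactate methyl is taken to sit in the outward (bowsprit) position of a boat‑like six‑membered transition state, so the aryloxypropanamide delivers oxygen to one face; the lactamide enantiomer that gives (S) at C4 is chosen by trial and used in step 3.

**Step 1**
Reactants: 1 5‑bromo‑2,4‑dihydroxybenzaldehyde; 2 (1E)‑prop‑1‑en‑1‑ylboronic acid
Product: 3 2,4‑dihydroxy‑5‑[(1E)‑prop‑1‑en‑1‑yl]benzaldehyde
Conditions: Pd(OAc)2 (3 mol%), SPhos (6 mol%), K3PO4, 1,4‑dioxane/H2O, 80 °C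
Reagents that add atoms: (1E)‑prop‑1‑en‑1‑ylboronic acid, C/C=C/B(O)O
Why: Suzuki–Miyaura coupling of the aryl bromide with the alkenylboronic acid should transfer the propenyl group with retention of its E geometry, and a dialkylbiarylphosphine palladium catalyst tolerates the free phenols and the aldehyde.

**Step 2**
Reactants: 3 2,4‑dihydroxy‑5‑[(1E)‑prop‑1‑en‑1‑yl]benzaldehyde; 4 chlorotriisopropylsilane
Product: 5 2‑hydroxy‑5‑[(1E)‑prop‑1‑en‑1‑yl]‑4‑[(triisopropylsilyl)oxy]benzaldehyde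
Conditions: TIPSCl (1.05 equiv), imidazole, DMF, 0 °C
Reagents that add atoms: chlorotriisopropylsilane, CC(C)[Si](Cl)(C(C)C)C(C)C
Why: Regioselective phenol silylation: the 4‑hydroxyl is the more acidic and accessible one because the 2‑hydroxyl is held in a hydrogen bond to the formyl oxygen, so one equivalent of silyl chloride should react at O4 only.

**Step 3**
Reactants: 5 2‑hydroxy‑5‑[(1E)‑prop‑1‑en‑1‑yl]‑4‑[(triisopropylsilyl)oxy]benzaldehyde; 6 2‑hydroxy‑N,N‑dimethylpropanamide (in the enantiomer that leads to the 4S target)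
Product: 7 2‑{2‑formyl‑4‑[(1E)‑prop‑1‑en‑1‑yl]‑5‑[(triisopropylsilyl)oxy]phenoxy}‑N,N‑dimethylpropanamide
Conditions: PPh3, DIAD, THF, 0 °C → rt
Reagents that add atoms: 2‑hydroxy‑N,N‑dimethylpropanamide, CC(O)C(=O)N(C)C
Why: Mitsunobu etherification of the remaining phenol proceeds by SN2 displacement of the oxyphosphonium at the lactamide carbinol carbon, so this centre is inverted in forming the aryl ether that later steers the dearomatisation.

**Step 4**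
Reactants: 7 2‑{2‑formyl‑4‑[(1E)‑prop‑1‑en‑1‑yl]‑5‑[(triisopropylsilyl)oxy]phenoxy}‑N,N‑dimethylpropanamide; 8 dimethyl (1‑diazo‑2‑oxopropyl)phosphonate
Product: 9 2‑{2‑ethynyl‑4‑[(1E)‑prop‑1‑en‑1‑yl]‑5‑[(triisopropylsilyl)oxy]phenoxy}‑N,N‑dimethylpropanamide
Conditions: K2CO3, MeOH, 0 °C → rt
Reagents that add atoms: dimethyl (1‑diazo‑2‑oxopropyl)phosphonate, CC(=O)C(=[N+]=[N-])P(=O)(OC)OC
Why: Ohira–Bestmann (Seyferth–Gilbert) homologation converts the aryl aldehyde into the terminal alkyne under carbonate/methanol conditions that should neither cleave the hindered aryl TIPS ether nor epimerise the amide α‑centre.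

**Step 5**
Reactants: 9 2‑{2‑ethynyl‑4‑[(1E)‑prop‑1‑en‑1‑yl]‑5‑[(triisopropylsilyl)oxy]phenoxy}‑N,N‑dimethylpropanamide; 10 trimethylaluminium; 11 4‑iodo‑1,2‑dimethoxybenzene
Product: 13 2‑{2‑[(1E)‑1‑(3,4‑dimethoxyphenyl)prop‑1‑en‑2‑yl]‑4‑[(1E)‑prop‑1‑en‑1‑yl]‑5‑[(triisopropylsilyl)oxy]phenoxy}‑N,N‑dimethylpropanamide, via alkenyldimethylalane 12 (not isolated)
Conditions: Me3Al (4 equiv), Cp2ZrCl2 (0.5 equiv), CH2Cl2, 0 °C → rt; volatiles removed in vacuo; then THF, 4‑iodo‑1,2‑dimethoxybenzene, ZnCl2 (20 mol%), Pd(PPh3)4 (5 mol%), rt → 45 °C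
Reagents that add atoms: trimethylaluminium, C[Al](C)C; 4‑iodo‑1,2‑dimethoxybenzene, COc1ccc(I)cc1OC
Why: Negishi Zr‑catalysed methylalumination followed in the same flask by Pd‑catalysed, Zn‑assisted cross‑coupling, a tandem with close precedent for terminal arylalkynes: the Cp2ZrCl2/Me3Al bimetallic adds CH3 and metal syn across the triple bond, methyl to the internal aryl‑bearing carbon (C8) and aluminium to the terminal carbon (C7), giving alkenylalane 12. Oxidative addition of 4‑iodoveratrole to Pd(0), alkenyl transfer from Al through Zn to Pd and reductive elimination then form the C7–aryl bond with retention of olefin geometry. No ring is closed and no stereocentre is formed; the element under control is the E geometry of C7=C8, which follows from syn carbometalation plus stereoretentive coupling. The step needs regioselectivity (the aryl group on the alkyne directs methyl to the benzylic carbon) and chemoselectivity for the terminal alkyne over the 1,2‑disubstituted propenyl olefin (internal alkenes are inert to Zr/Al methylmetalation). It also needs a ring that survives Me3Al, which is why the cyclohexadienone is carried as the aromatic resorcinol diether: arene, silyl ether and tertiary amide (as its Lewis adduct, hence excess Me3Al) are tolerated, whereas a dienone would not be. Removing excess Me3Al before the coupling suppresses methyl transfer to the aryl iodide, and the lactate centre is untouched because no base able to enolise the amide is present.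

**Step 6**
Reactants: 13 2‑{2‑[(1E)‑1‑(3,4‑dimethoxyphenyl)prop‑1‑en‑2‑yl]‑4‑[(1E)‑prop‑1‑en‑1‑yl]‑5‑[(triisopropylsilyl)oxy]phenoxy}‑N,N‑dimethylpropanamide
Product: 14 2‑{2‑[(1E)‑1‑(3,4‑dimethoxyphenyl)prop‑1‑en‑2‑yl]‑5‑hydroxy‑4‑[(1E)‑prop‑1‑en‑1‑yl]phenoxy}‑N,N‑dimethylpropanamide
Conditions: TBAF, AcOH (1:1), THF, 0 °C
Reagents that add atoms: none
Why: Fluoride‑mediated cleavage of the aryl silyl ether, buffered with acetic acid so that the amide α‑centre is not exposed to basic phenoxide, should liberate the phenol needed for oxidation.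

**Step 7**
Reactants: 14 2‑{2‑[(1E)‑1‑(3,4‑dimethoxyphenyl)prop‑1‑en‑2‑yl]‑5‑hydroxy‑4‑[(1E)‑prop‑1‑en‑1‑yl]phenoxy}‑N,N‑dimethylpropanamide
Product: 16 (8aS)‑8a‑[(1E)‑1‑(3,4‑dimethoxyphenyl)prop‑1‑en‑2‑yl]‑3‑methyl‑7‑[(1E)‑prop‑1‑en‑1‑yl]‑3H‑1,4‑benzodioxine‑2,6(8aH)‑dione, via cyclic O‑alkyl iminium trifluoroacetate 15 (not isolated)
Conditions: PhI(OCOCF3)2 (1.1 equiv), CH2Cl2/MeCN, −40 °C; then H2O, −40 → 0 °C
Reagents that add atoms: water, O
Why: Hypervalent‑iodine oxidative dearomatisation of a resorcinol ether directed by a lactamide tether: the phenol is oxidised to a phenoxenium‑type cation, the amide oxygen (which can reach C4 only through a six‑membered transition state) traps it para to the phenol oxygen to give iminium ether 15, and water hydrolyses this to lactone 16; the new quaternary stereocentre C4 is set by the lactate centre, whose methyl group takes the outward position of the boat‑like transition state so that, with the lactamide enantiomer chosen for this purpose, oxygen is delivered to the face giving (S).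

**Step 8**
Reactants: 16 (8aS)‑8a‑[(1E)‑1‑(3,4‑dimethoxyphenyl)prop‑1‑en‑2‑yl]‑3‑methyl‑7‑[(1E)‑prop‑1‑en‑1‑yl]‑3H‑1,4‑benzodioxine‑2,6(8aH)‑dione
Product: 18 (4S)‑4‑[(1E)‑1‑(3,4‑dimethoxyphenyl)prop‑1‑en‑2‑yl]‑4‑hydroxy‑5‑methoxy‑2‑[(1E)‑prop‑1‑en‑1‑yl]cyclohexa‑2,5‑dien‑1‑one, via ring‑opened hydroxy ester 17 (not isolated)
Conditions: NaOMe (0.2 equiv), MeOH, −10 °C → rt
Reagents that add atoms: methanol, CO
Why: Methoxide‑catalysed transesterification opens the lactone to ester 17, and addition–elimination of methoxide at C5 of the vinylogous ester then expels the better‑stabilised lactate alkoxide, so the auxiliary leaves as methyl lactate while the C4–O bond, and with it the stereocentre, is never broken.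

**Step 9**
Reactants: 18 (4S)‑4‑[(1E)‑1‑(3,4‑dimethoxyphenyl)prop‑1‑en‑2‑yl]‑4‑hydroxy‑5‑methoxy‑2‑[(1E)‑prop‑1‑en‑1‑yl]cyclohexa‑2,5‑dien‑1‑one; 19 iodomethane
Product: 20 (4S)‑4‑[(1E)‑1‑(3,4‑dimethoxyphenyl)prop‑1‑en‑2‑yl]‑4,5‑dimethoxy‑2‑[(1E)‑prop‑1‑en‑1‑yl]cyclohexa‑2,5‑dien‑1‑one
Conditions: NaH (1.2 equiv), MeI (3 equiv), THF, 0 °C
Reagents that add atoms: iodomethane, CI
Why: Williamson O‑methylation of the tertiary p‑quinol alkoxide, a known transformation of 4‑hydroxycyclohexa‑2,5‑dienones, should give the methyl ether with retention at C4 because only the O–H bond is involved.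

**Compound list**

1 | 5‑bromo‑2,4‑dihydroxybenzaldehyde | O=Cc1cc(Br)c(O)cc1O | starting material
2 | (1E)‑prop‑1‑en‑1‑ylboronic acid | C/C=C/B(O)O | starting material
3 | 2,4‑dihydroxy‑5‑[(1E)‑prop‑1‑en‑1‑yl]benzaldehyde | C/C=C/c1cc(C=O)c(O)cc1O | intermediate
4 | chlorotriisopropylsilane | CC(C)[Si](Cl)(C(C)C)C(C)C | starting material
5 | 2‑hydroxy‑5‑[(1E)‑prop‑1‑en‑1‑yl]‑4‑[(triisopropylsilyl)oxy]benzaldehyde | C/C=C/c1cc(C=O)c(O)cc1O[Si](C(C)C)(C(C)C)C(C)C | intermediate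
6 | 2‑hydroxy‑N,N‑dimethylpropanamide (one enantiomer; the lactate centre is drawn and named without its configuration throughout) | CC(O)C(=O)N(C)C | starting material
7 | 2‑{2‑formyl‑4‑[(1E)‑prop‑1‑en‑1‑yl]‑5‑[(triisopropylsilyl)oxy]phenoxy}‑N,N‑dimethylpropanamide | C/C=C/c1cc(C=O)c(OC(C)C(=O)N(C)C)cc1O[Si](C(C)C)(C(C)C)C(C)C | intermediate
8 | dimethyl (1‑diazo‑2‑oxopropyl)phosphonate | CC(=O)C(=[N+]=[N-])P(=O)(OC)OC | starting material
9 | 2‑{2‑ethynyl‑4‑[(1E)‑prop‑1‑en‑1‑yl]‑5‑[(triisopropylsilyl)oxy]phenoxy}‑N,N‑dimethylpropanamide | C/C=C/c1cc(C#C)c(OC(C)C(=O)N(C)C)cc1O[Si](C(C)C)(C(C)C)C(C)C | intermediate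
10 | trimethylaluminium | C[Al](C)C | starting material
11 | 4‑iodo‑1,2‑dimethoxybenzene | COc1ccc(I)cc1OC | starting material
12 | 2‑{2‑[(1E)‑1‑(dimethylalumanyl)prop‑1‑en‑2‑yl]‑4‑[(1E)‑prop‑1‑en‑1‑yl]‑5‑[(triisopropylsilyl)oxy]phenoxy}‑N,N‑dimethylpropanamide | C/C=C/c1cc(/C(C)=C/[Al](C)C)c(OC(C)C(=O)N(C)C)cc1O[Si](C(C)C)(C(C)C)C(C)C | intermediate
13 | 2‑{2‑[(1E)‑1‑(3,4‑dimethoxyphenyl)prop‑1‑en‑2‑yl]‑4‑[(1E)‑prop‑1‑en‑1‑yl]‑5‑[(triisopropylsilyl)oxy]phenoxy}‑N,N‑dimethylpropanamide | C/C=C/c1cc(/C(C)=C/c2ccc(OC)c(OC)c2)c(OC(C)C(=O)N(C)C)cc1O[Si](C(C)C)(C(C)C)C(C)C | intermediate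
14 | 2‑{2‑[(1E)‑1‑(3,4‑dimethoxyphenyl)prop‑1‑en‑2‑yl]‑5‑hydroxy‑4‑[(1E)‑prop‑1‑en‑1‑yl]phenoxy}‑N,N‑dimethylpropanamide | C/C=C/c1cc(/C(C)=C/c2ccc(OC)c(OC)c2)c(OC(C)C(=O)N(C)C)cc1O | intermediate
15 | N‑{(8aS)‑8a‑[(1E)‑1‑(3,4‑dimethoxyphenyl)prop‑1‑en‑2‑yl]‑3‑methyl‑6‑oxo‑7‑[(1E)‑prop‑1‑en‑1‑yl]‑6,8a‑dihydro‑1,4‑benzodioxin‑2(3H)‑ylidene}‑N‑methylmethanaminium trifluoroacetate | C/C=C/C1=C[C@@]2(/C(C)=C/c3ccc(OC)c(OC)c3)OC(=[N+](C)C)C(C)OC2=CC1=O.[O-]C(=O)C(F)(F)F | intermediate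
16 | (8aS)‑8a‑[(1E)‑1‑(3,4‑dimethoxyphenyl)prop‑1‑en‑2‑yl]‑3‑methyl‑7‑[(1E)‑prop‑1‑en‑1‑yl]‑3H‑1,4‑benzodioxine‑2,6(8aH)‑dione | C/C=C/C1=C[C@@]2(/C(C)=C/c3ccc(OC)c(OC)c3)OC(=O)C(C)OC2=CC1=O | intermediate
17 | methyl 2‑({(6S)‑6‑[(1E)‑1‑(3,4‑dimethoxyphenyl)prop‑1‑en‑2‑yl]‑6‑hydroxy‑3‑oxo‑4‑[(1E)‑prop‑1‑en‑1‑yl]cyclohexa‑1,4‑dien‑1‑yl}oxy)propanoate | C/C=C/C1=C[C@](O)(/C(C)=C/c2ccc(OC)c(OC)c2)C(OC(C)C(=O)OC)=CC1=O | intermediate
18 | (4S)‑4‑[(1E)‑1‑(3,4‑dimethoxyphenyl)prop‑1‑en‑2‑yl]‑4‑hydroxy‑5‑methoxy‑2‑[(1E)‑prop‑1‑en‑1‑yl]cyclohexa‑2,5‑dien‑1‑one | C/C=C/C1=C[C@](O)(/C(C)=C/c2ccc(OC)c(OC)c2)C(OC)=CC1=O | intermediate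
19 | iodomethane | CI | starting material
20 | (4S)‑4‑[(1E)‑1‑(3,4‑dimethoxyphenyl)prop‑1‑en‑2‑yl]‑4,5‑dimethoxy‑2‑[(1E)‑prop‑1‑en‑1‑yl]cyclohexa‑2,5‑dien‑1‑one | C/C=C/C1=C[C@](OC)(/C(C)=C/c2ccc(OC)c(OC)c2)C(OC)=CC1=O | target

**Step count and risk**

Total steps: 9. Longest linear sequence: 9 (1 → 20).

Steps most likely to fail:

1. Step 7. The oxidised phenol is a cation delocalised through C8=C7 into the dimethoxyphenyl ring, so capture at the remote benzylic carbon C7, over‑oxidation of the electron‑rich stilbene, ionisation of the doubly allylic acyloxy group of 16, or insufficient facial bias may intervene. The fallback attaches the aryl group only after dearomatisation; it sets out from 9 and returns at 20. Methylalumination of 9 as in step 5 followed by iodinolysis (I2, THF, −30 °C) should give 2‑{2‑[(1E)‑1‑iodoprop‑1‑en‑2‑yl]‑4‑[(1E)‑prop‑1‑en‑1‑yl]‑5‑[(triisopropylsilyl)oxy]phenoxy}‑N,N‑dimethylpropanamide F1. Desilylation (TBAF/AcOH) should give 2‑{5‑hydroxy‑2‑[(1E)‑1‑iodoprop‑1‑en‑2‑yl]‑4‑[(1E)‑prop‑1‑en‑1‑yl]phenoxy}‑N,N‑dimethylpropanamide F2, whose iodoalkene cannot stabilise a cation at C7. Oxidation with PhI(OCOCF3)2 and then water (tether enantiomer chosen for the required C4 configuration) should give (8aS)‑8a‑[(1E)‑1‑iodoprop‑1‑en‑2‑yl]‑3‑methyl‑7‑[(1E)‑prop‑1‑en‑1‑yl]‑3H‑1,4‑benzodioxine‑2,6(8aH)‑dione F3. NaOMe/MeOH should give (4S)‑4‑hydroxy‑4‑[(1E)‑1‑iodoprop‑1‑en‑2‑yl]‑5‑methoxy‑2‑[(1E)‑prop‑1‑en‑1‑yl]cyclohexa‑2,5‑dien‑1‑one F4, and NaH/MeI should give (4S)‑4‑[(1E)‑1‑iodoprop‑1‑en‑2‑yl]‑4,5‑dimethoxy‑2‑[(1E)‑prop‑1‑en‑1‑yl]cyclohexa‑2,5‑dien‑1‑one F5. Suzuki–Miyaura coupling of F5 with (3,4‑dimethoxyphenyl)boronic acid (Pd(PPh3)4, K3PO4, THF/H2O, rt) should then form the same vinyl–aryl bond and give 20.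

2. Step 5. Complexation of the aluminium and zirconium species by the amide and the ortho ether oxygen may retard or misdirect the carbometalation, the alkyne C–H may be metalated, or methyl transfer may compete with alkenyl transfer in the coupling. The fallback sets out from 9 and returns at 13. Copper‑catalysed methylboration (CuCl/Xantphos, B2pin2, MeI, LiOtBu, THF, rt; syn borylcupration with boron on the terminal carbon, then methylation of the alkenylcopper) should give the isolable N,N‑dimethyl‑2‑{4‑[(1E)‑prop‑1‑en‑1‑yl]‑2‑[(1E)‑1‑(4,4,5,5‑tetramethyl‑1,3,2‑dioxaborolan‑2‑yl)prop‑1‑en‑2‑yl]‑5‑[(triisopropylsilyl)oxy]phenoxy}propanamide F6. Suzuki–Miyaura coupling of F6 with 11 (Pd(dppf)Cl2, K3PO4, dioxane/H2O, 60 °C) should give 13.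

3. Step 8. Methoxide may add at C3 of the cross‑conjugated dienone, or the free tertiary alkoxide may degrade, before alkoxy exchange at C5 is complete. The fallback sets out from 16 and returns at 20, methylating before the exchange. Neutral methanolysis of 16 (MeOH, DMAP cat., rt) should allow 17 to be isolated. Methylation of its tertiary hydroxyl without strong base (MeI, Ag2O, MeCN, rt) should give methyl 2‑({(6S)‑6‑[(1E)‑1‑(3,4‑dimethoxyphenyl)prop‑1‑en‑2‑yl]‑6‑methoxy‑3‑oxo‑4‑[(1E)‑prop‑1‑en‑1‑yl]cyclohexa‑1,4‑dien‑1‑yl}oxy)propanoate F7. Alkoxy exchange at C5 of F7 (NaOMe cat., MeOH, −20 °C) should then give 20 directly.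

**Further compounds**

F1 | step 7 | 2‑{2‑[(1E)‑1‑iodoprop‑1‑en‑2‑yl]‑4‑[(1E)‑prop‑1‑en‑1‑yl]‑5‑[(triisopropylsilyl)oxy]phenoxy}‑N,N‑dimethylpropanamide | C/C=C/c1cc(/C(C)=C/I)c(OC(C)C(=O)N(C)C)cc1O[Si](C(C)C)(C(C)C)C(C)C
F2 | step 7 | 2‑{5‑hydroxy‑2‑[(1E)‑1‑iodoprop‑1‑en‑2‑yl]‑4‑[(1E)‑prop‑1‑en‑1‑yl]phenoxy}‑N,N‑dimethylpropanamide | C/C=C/c1cc(/C(C)=C/I)c(OC(C)C(=O)N(C)C)cc1O
F3 | step 7 | (8aS)‑8a‑[(1E)‑1‑iodoprop‑1‑en‑2‑yl]‑3‑methyl‑7‑[(1E)‑prop‑1‑en‑1‑yl]‑3H‑1,4‑benzodioxine‑2,6(8aH)‑dione | C/C=C/C1=C[C@@]2(/C(C)=C/I)OC(=O)C(C)OC2=CC1=O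
F4 | step 7 | (4S)‑4‑hydroxy‑4‑[(1E)‑1‑iodoprop‑1‑en‑2‑yl]‑5‑methoxy‑2‑[(1E)‑prop‑1‑en‑1‑yl]cyclohexa‑2,5‑dien‑1‑one | C/C=C/C1=C[C@](O)(/C(C)=C/I)C(OC)=CC1=O
F5 | step 7 | (4S)‑4‑[(1E)‑1‑iodoprop‑1‑en‑2‑yl]‑4,5‑dimethoxy‑2‑[(1E)‑prop‑1‑en‑1‑yl]cyclohexa‑2,5‑dien‑1‑one | C/C=C/C1=C[C@](OC)(/C(C)=C/I)C(OC)=CC1=O
F6 | step 5 | N,N‑dimethyl‑2‑{4‑[(1E)‑prop‑1‑en‑1‑yl]‑2‑[(1E)‑1‑(4,4,5,5‑tetramethyl‑1,3,2‑dioxaborolan‑2‑yl)prop‑1‑en‑2‑yl]‑5‑[(triisopropylsilyl)oxy]phenoxy}propanamide | C/C=C/c1cc(/C(C)=C/B2OC(C)(C)C(C)(C)O2)c(OC(C)C(=O)N(C)C)cc1O[Si](C(C)C)(C(C)C)C(C)C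
F7 | step 8 | methyl 2‑({(6S)‑6‑[(1E)‑1‑(3,4‑dimethoxyphenyl)prop‑1‑en‑2‑yl]‑6‑methoxy‑3‑oxo‑4‑[(1E)‑prop‑1‑en‑1‑yl]cyclohexa‑1,4‑dien‑1‑yl}oxy)propanoate | C/C=C/C1=C[C@](OC)(/C(C)=C/c2ccc(OC)c(OC)c2)C(OC(C)C(=O)OC)=CC1=O
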